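**Plan**

1. Labels: C1–C5 is the chain on the ether CH (C6); C7 the methyl-bearing bridgehead; C8–C9 the ring CH2CH2; C10 the carbinol; C11 the quaternary bridgehead; C12–C16 its chain; C19 the lactone C=O. Enabling feature: C7 holds CH3, the lactone ester oxygen and C8, and faces C11 across the six-membered 1,4-dioxan-2-one ring (1,4-relation). An exocyclic C7=CH2 enol lactone maps onto it once the CH2 gains hydrogen and C7 gains carbon, and a three-carbon enone on C11 is just long enough to reach it.
2. Cuts: C15–C16 and C14=C15 (hydroxymethyl Stille coupling, iodo-olefination); C3–C4 (Negishi); C7–C8 (radical conjugate addition, opens the carbocyclic bridge); C11–C12 (Michael); O–C7 (alkyne hydrocarboxylation); O–C11 (O–H insertion).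
3. Forward: ether bond O–C11, then the dioxanone ring (6-exo-dig), then quaternary C11, then the C8–C10 bridge closes the 6,8-dioxabicyclo[3.2.2]nonane cage, then chain C1–C5, then chain C12–C16, last the C10 hydroxyl and desilylation.
4. Stereocentres: C6 from asymmetric transfer hydrogenation of an ynone; C11 by attack on the ring enolate anti to the C6 side chain; C7 relayed from C11 by the bridging closure; C10 by reagent-controlled CBS reduction.
5. Alkenes: Z C2=C3 from directed trans-hydroalumination/iodination of but-2-yn-1-ol and a retentive coupling; Z C14=C15 from the iodoethylidene Wittig reaction and a retentive hydroxymethylation.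

Key step: step 11

Assumption: C4 travels as a primary chloride and C14 as a 1,3-dioxolane, so that the radical step meets no second alkene, no free aldehyde and no silyl ether.
Remark: the O–H insertion product, the acid and the lactone made from it are mixtures at C11 (partly enolised); this centre is fixed only in the Michael step.

**Route**

Step 1
Reactants: 1 3-chloropropanoyl chloride; 2 bis(trimethylsilyl)acetylene
Product: 3 5-chloro-1-(trimethylsilyl)pent-1-yn-3-one
Conditions: AlCl3, CH2Cl2, 0 °C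
Reagents that add atoms: none
Why: Friedel–Crafts-type ipso acylation of the bis-silyl alkyne by the AlCl3-activated acid chloride stops after one acylation because the ynone formed is deactivated, and the β-chloro ketone is stable under these acidic conditions.

Step 2
Reactants: 3 5-chloro-1-(trimethylsilyl)pent-1-yn-3-one
Product: 4 (3S)-5-chloro-1-(trimethylsilyl)pent-1-yn-3-ol
Conditions: Ru[(S,S)-TsNCH(Ph)CH(Ph)NH](p-cymene) (1 mol%), i-PrOH, rt
Reagents that add atoms: none
Why: Noyori asymmetric transfer hydrogenation of a 1-silyl ynone should, with the (S,S)-ligand, deliver hydride to the face that gives the S carbinol (the future C6), the sense known for this ketone class, and the base-free amido complex spares the β-chloro ketone until it has been reduced.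

Step 3
Reactants: 4 (3S)-5-chloro-1-(trimethylsilyl)pent-1-yn-3-ol
Product: 5 (3S)-5-chloropent-1-yn-3-ol
Conditions: K2CO3 (cat.), MeOH, 0 °C
Reagents that add atoms: none
Why: Carbonate-catalysed methanolysis of the alkynyl C–Si bond (protodesilylation) is selective for the sp-bound silicon and leaves the carbinol centre and the primary chloride untouched at 0 °C.

Step 4
Reactants: 1 3-chloropropanoyl chloride; 6 Meldrum's acid
Product: 8 tert-butyl 5-chloro-3-oxopentanoate, via acyl Meldrum's acid 7 (not isolated)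
Conditions: pyridine, CH2Cl2, 0 °C to rt; then t-BuOH, PhMe, 90 °C
Reagents that add atoms: tert-butanol, CC(C)(C)O
Why: C-acylation of Meldrum's acid followed by thermal loss of acetone and CO2 to an acyl ketene that tert-butanol captures is the standard Meldrum's acid synthesis of β-keto esters and needs no base stronger than pyridine.

Step 5
Reactants: 8 tert-butyl 5-chloro-3-oxopentanoate
Product: 9 tert-butyl 5-chloro-2-diazo-3-oxopentanoate
Conditions: 4-AcNHC6H4SO2N3, Et3N (1.05 equiv), MeCN, 0 °C
Reagents that add atoms: 4-acetamidobenzenesulfonyl azide, CC(=O)Nc1ccc(cc1)S(=O)(=O)N=[N+]=[N-]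
Why: Regitz diazo transfer from a sulfonyl azide to the doubly activated methylene is fast at 0 °C, so one equivalent of amine suffices and loss of HCl from the chloroethyl ketone is held back.

Step 6
Reactants: 5 (3S)-5-chloropent-1-yn-3-ol; 9 tert-butyl 5-chloro-2-diazo-3-oxopentanoate
Product: 10 tert-butyl 5-chloro-2-{[(3S)-5-chloropent-1-yn-3-yl]oxy}-3-oxopentanoate (both C2 epimers)
Conditions: Rh2(OAc)4 (1 mol%), CH2Cl2, 40 °C, slow addition of 9
Reagents that add atoms: none
Why: O–H insertion of the rhodium carbenoid of an acceptor/acceptor diazo compound into the secondary alcohol is faster than cyclopropenation of the terminal alkyne and forms the C11–O bond without touching any bond at C6, whose configuration is therefore retained; C11 arises as both epimers, which is harmless because it is re-formed from an enolate in step 8.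

Step 7
Reactants: 10 tert-butyl 5-chloro-2-{[(3S)-5-chloropent-1-yn-3-yl]oxy}-3-oxopentanoate
Product: 12 (5S)-5-(2-chloroethyl)-3-(3-chloropropanoyl)-6-methylidene-1,4-dioxan-2-one, via β-keto acid 11 (not isolated)
Conditions: TFA, CH2Cl2, 0 °C; evaporate; then AuCl (5 mol%), K2CO3 (10 mol%), MeCN, rt
Reagents that add atoms: none
Why: Acidolysis of the tert-butyl ester and immediate gold-catalysed cycloisomerisation of the alkynoic acid (6-exo-dig, Markovnikov attack of the carboxylate on the internal alkyne carbon C7) should give the exocyclic enol lactone, the catalytic carbonate making the carboxylate the dominant nucleophile and slowing decarboxylation of the β-keto acid.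

Step 8
Reactants: 12 (5S)-5-(2-chloroethyl)-3-(3-chloropropanoyl)-6-methylidene-1,4-dioxan-2-one; 13 acrolein
Product: 14 (3R,5S)-5-(2-chloroethyl)-3-(3-chloropropanoyl)-6-methylidene-3-(3-oxopropyl)-1,4-dioxan-2-one
Conditions: i-Pr2NEt (10 mol%), CH2Cl2, −20 °C
Reagents that add atoms: none
Why: Amine-catalysed Michael addition of the acidic β-keto lactone to acrolein creates the quaternary C11, and the flat ring enolate should be attacked on the face opposite the 2-chloroethyl group on C6 (pseudo-axial next to the exocyclic methylene), as in alkylations of 5-substituted morpholin-2-one and 1,4-dioxan-2-one enolates, so that C12 enters trans to C5 and the acyl arm is left cis to it.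

Step 9
Reactants: 14 (3R,5S)-5-(2-chloroethyl)-3-(3-chloropropanoyl)-6-methylidene-3-(3-oxopropyl)-1,4-dioxan-2-one
Product: 15 (3R,5S)-5-(2-chloroethyl)-3-(3-chloropropanoyl)-3-[2-(1,3-dioxolan-2-yl)ethyl]-6-methylidene-1,4-dioxan-2-one
Conditions: (TMSOCH2)2, TMSOTf (5 mol%), CH2Cl2, −78 °C
Reagents that add atoms: 1,2-bis(trimethylsilyloxy)ethane, C[Si](C)(C)OCCO[Si](C)(C)C
Why: Noyori acetalisation with the bis-silylated diol and catalytic TMSOTf is aprotic, selective for the aldehyde over the hindered α-quaternary ketone and avoids the alcohol/acid mixtures that would solvolyse the enol lactone, and the acetal later keeps the iron enolate of the radical step from an intramolecular aldol reaction.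

Step 10
Reactants: 15 (3R,5S)-5-(2-chloroethyl)-3-(3-chloropropanoyl)-3-[2-(1,3-dioxolan-2-yl)ethyl]-6-methylidene-1,4-dioxan-2-one
Product: 16 (3R,5S)-5-(2-chloroethyl)-3-[2-(1,3-dioxolan-2-yl)ethyl]-6-methylidene-3-(prop-2-enoyl)-1,4-dioxan-2-one
Conditions: Et3N, CH2Cl2, 0 °C
Reagents that add atoms: none
Why: E1cB elimination of HCl from the β-chloro ketone with a tertiary amine unveils the vinyl ketone, while the primary chloride at C4 has no acidifying neighbour and stays.

Step 11
Reactants: 16 (3R,5S)-5-(2-chloroethyl)-3-[2-(1,3-dioxolan-2-yl)ethyl]-6-methylidene-3-(prop-2-enoyl)-1,4-dioxan-2-one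
Product: 17 (1R,5R,9S)-9-(2-chloroethyl)-1-[2-(1,3-dioxolan-2-yl)ethyl]-5-methyl-6,8-dioxabicyclo[3.2.2]nonane-2,7-dione
Conditions: Fe(acac)3 (30 mol%), PhSiH2(Oi-Pr) (2.5 equiv), THF/i-PrOH 10:1, 0.01 M, rt
Reagents that add atoms: none
Why: Proposed new method: an iron hydride formed from Fe(acac)3 and the silane should transfer a hydrogen atom to the CH2 terminus of the exocyclic enol ester, which turns that carbon into the C7 methyl group and leaves a nucleophilic tertiary α-acyloxy radical at C7; the radical adds to the unsubstituted β-carbon C8 of the vinyl ketone, and the α-keto radical so formed is reduced by iron and protonated by i-PrOH. The closest known reaction type is the iron-catalysed reductive coupling of donor olefins (enol ethers among them) with enones, a metal-hydride hydrogen atom transfer followed by Giese addition; the enol ester donor and the bridging ring size are the untested parts. The ring closes 7-endo-trig (C7, C8, C9, C10, C11 plus either two-atom half of the dioxanone), polarity-matched at C8, whereas 6-exo attack at the α-carbon C9 is mismatched; because C7 and C11 lie 1,4 across the six-membered ring, this closure bridges it to the 6,8-dioxabicyclo[3.2.2]nonane. The new stereocentre C7 is dictated by C11: the planar radical can bond only on the ring face that carries the acryloyl arm, so the C7–C8 bond forms cis to C10 and the methyl group ends outside the cage. The step needs hydrogen atom transfer to the 1,1-disubstituted, oxygen-substituted alkene in preference to the enone, and ring closure faster than reduction of the C7 radical; the fixed cis-1,4 placement of radical and acceptor, high dilution and the absence of any other alkene (the chains end in a chloride and an acetal) should secure both, and i-PrOH in place of EtOH protects the enol lactone from solvolysis.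

Step 12
Reactants: 17 (1R,5R,9S)-9-(2-chloroethyl)-1-[2-(1,3-dioxolan-2-yl)ethyl]-5-methyl-6,8-dioxabicyclo[3.2.2]nonane-2,7-dione
Product: 18 (1R,5R,9S)-1-[2-(1,3-dioxolan-2-yl)ethyl]-9-(2-iodoethyl)-5-methyl-6,8-dioxabicyclo[3.2.2]nonane-2,7-dione
Conditions: NaI, butan-2-one, 80 °C
Reagents that add atoms: sodium iodide, [Na+].[I-]
Why: Finkelstein exchange at the unhindered primary chloride is driven by precipitation of NaCl and leaves ketone, lactone and acetal unchanged.

Step 13
Reactants: 19 but-2-yn-1-ol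
Product: 21 (Z)-3-iodobut-2-en-1-ol, via cyclic alkenylaluminate 20 (not isolated)
Conditions: NaAlH2(OCH2CH2OMe)2, THF, 0 °C to rt; then I2, −78 °C
Reagents that add atoms: iodine, II
Why: Hydroxyl-directed trans-hydroalumination of the propargylic alcohol puts aluminium on C3 cis to the CH2O group in a five-membered aluminate, and iodinolysis of the C–Al bond occurs with retention, which fixes the Z geometry.

Step 14
Reactants: 21 (Z)-3-iodobut-2-en-1-ol
Product: 22 tert-butyl{[(2Z)-3-iodobut-2-en-1-yl]oxy}diphenylsilane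
Conditions: TBDPSCl, imidazole, CH2Cl2, rt
Reagents that add atoms: tert-butyl(chloro)diphenylsilane, CC(C)(C)[Si](Cl)(c1ccccc1)c1ccccc1
Why: Silylation of the primary alcohol with a silyl chloride and imidazole is routine, and the TBDPS ether is chosen because it survives the acetal hydrolysis of step 16.

Step 15
Reactants: 18 (1R,5R,9S)-1-[2-(1,3-dioxolan-2-yl)ethyl]-9-(2-iodoethyl)-5-methyl-6,8-dioxabicyclo[3.2.2]nonane-2,7-dione; 22 tert-butyl{[(2Z)-3-iodobut-2-en-1-yl]oxy}diphenylsilane
Product: 24 (1R,5R,9S)-9-[(3Z)-5-{[tert-butyl(diphenyl)silyl]oxy}-3-methylpent-3-en-1-yl]-1-[2-(1,3-dioxolan-2-yl)ethyl]-5-methyl-6,8-dioxabicyclo[3.2.2]nonane-2,7-dione, via alkylzinc iodide 23 (not isolated)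
Conditions: Zn dust, LiCl, THF, 40 °C; then 22, PdCl2(dppf) (5 mol%), THF, 50 °C
Reagents that add atoms: none
Why: LiCl-promoted insertion of zinc into the primary C–I bond gives an alkylzinc iodide that tolerates ketone, lactone and acetal, and its Negishi sp3–sp2 coupling with the vinyl iodide proceeds with retention, carrying the Z geometry of 22 into C2=C3.

Step 16
Reactants: 24 (the dioxolane from step 15)
Product: 25 3-[(1R,5R,9S)-9-[(3Z)-5-{[tert-butyl(diphenyl)silyl]oxy}-3-methylpent-3-en-1-yl]-5-methyl-2,7-dioxo-6,8-dioxabicyclo[3.2.2]nonan-1-yl]propanal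
Conditions: PPTS, acetone/H2O 10:1, 55 °C
Reagents that add atoms: water, O
Why: PPTS-catalysed hydrolysis of the dioxolane is mild enough to leave the TBDPS ether, the trisubstituted alkene and the lactone intact.

Step 17
Reactants: 25 (the aldehyde from step 16)
Product: 26 (1R,5R,9S)-9-[(3Z)-5-{[tert-butyl(diphenyl)silyl]oxy}-3-methylpent-3-en-1-yl]-1-[(3Z)-4-iodopent-3-en-1-yl]-5-methyl-6,8-dioxabicyclo[3.2.2]nonane-2,7-dione
Conditions: EtPPh3I, n-BuLi, THF, rt; I2, −78 °C; NaN(SiMe3)2, −78 to −20 °C; then 25, −78 °C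
Reagents that add atoms: ethyltriphenylphosphonium iodide, CC[P+](c1ccccc1)(c1ccccc1)c1ccccc1.[I-]; iodine, II
Why: Stork–Zhao-type Wittig olefination with the α-iodoethylidene ylide converts aldehydes into (Z)-2-iodoalk-2-enes with iodine cis to the chain, and at −78 °C the aldehyde reacts far faster than the hindered, α-quaternary C10 ketone.

Step 18
Reactants: 26 (the vinyl iodide ketone from step 17)
Product: 27 (1R,2S,5R,9S)-9-[(3Z)-5-{[tert-butyl(diphenyl)silyl]oxy}-3-methylpent-3-en-1-yl]-2-hydroxy-1-[(3Z)-4-iodopent-3-en-1-yl]-5-methyl-6,8-dioxabicyclo[3.2.2]nonan-7-one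
Conditions: (R)-Me-CBS (0.5 equiv), catecholborane, PhMe, −78 °C
Reagents that add atoms: none
Why: Corey–Bakshi–Shibata reduction puts C10 under reagent control: the (R)-oxazaborolidine distinguishes quaternary C11 from methylene C9 and should deliver hydride from the groove on the ether-bridge side to give the 2S alcohol with the hydroxyl syn to the lactone bridge, while catecholborane at −78 °C leaves alkenes, vinyl iodide and lactone alone.

Step 19
Reactants: 27 (the 2S alcohol from step 18)
Product: 28 (1R,2S,5R,9S)-9-[(3Z)-5-{[tert-butyl(diphenyl)silyl]oxy}-3-methylpent-3-en-1-yl]-2-hydroxy-1-[(3Z)-5-hydroxy-4-methylpent-3-en-1-yl]-5-methyl-6,8-dioxabicyclo[3.2.2]nonan-7-one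
Conditions: Bu3SnCH2OH, Pd(PPh3)4 (10 mol%), 1,4-dioxane, 90 °C
Reagents that add atoms: (tributylstannyl)methanol, CCCC[Sn](CCCC)(CCCC)CO
Why: Stille coupling of (tributylstannyl)methanol transfers the hydroxymethyl group to the vinyl iodide with retention, so CH2OH ends cis to the chain (Z at C14=C15) and no hydride reagent that could open the lactone is needed.

Step 20
Reactants: 28 (the mono-silyl ether from step 19)
Product: 29 (1R,2S,5R,9S)-2-hydroxy-1-[(3Z)-5-hydroxy-4-methylpent-3-en-1-yl]-9-[(3Z)-5-hydroxy-3-methylpent-3-en-1-yl]-5-methyl-6,8-dioxabicyclo[3.2.2]nonan-7-one (CNP0105745.1)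
Conditions: HF·pyridine, pyridine, THF, 0 °C to rt
Reagents that add atoms: none
Why: Buffered HF·pyridine cleaves the Si–O bond of the primary silyl ether and is neither basic nor acidic enough to disturb the lactone or ionise the allylic alcohols.

**Compound list**

1 | 3-chloropropanoyl chloride | ClCCC(=O)Cl | starting material
2 | bis(trimethylsilyl)acetylene | C[Si](C)(C)C#C[Si](C)(C)C | starting material
3 | 5-chloro-1-(trimethylsilyl)pent-1-yn-3-one | C[Si](C)(C)C#CC(=O)CCCl | intermediate
4 | (3S)-5-chloro-1-(trimethylsilyl)pent-1-yn-3-ol | C[Si](C)(C)C#C[C@@H](O)CCCl | intermediate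
5 | (3S)-5-chloropent-1-yn-3-ol | C#C[C@@H](O)CCCl | intermediate
6 | Meldrum's acid (2,2-dimethyl-1,3-dioxane-4,6-dione) | CC1(C)OC(=O)CC(=O)O1 | starting material
7 | 5-(3-chloro-1-hydroxypropylidene)-2,2-dimethyl-1,3-dioxane-4,6-dione (acyl Meldrum's acid, not isolated) | CC1(C)OC(=O)C(=C(O)CCCl)C(=O)O1 | intermediate
8 | tert-butyl 5-chloro-3-oxopentanoate | CC(C)(C)OC(=O)CC(=O)CCCl | intermediate
9 | tert-butyl 5-chloro-2-diazo-3-oxopentanoate | CC(C)(C)OC(=O)C(=[N+]=[N-])C(=O)CCCl | intermediate
10 | tert-butyl 5-chloro-2-{[(3S)-5-chloropent-1-yn-3-yl]oxy}-3-oxopentanoate (both C2 epimers) | CC(C)(C)OC(=O)C(O[C@@H](CCCl)C#C)C(=O)CCCl | intermediate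
11 | 5-chloro-2-{[(3S)-5-chloropent-1-yn-3-yl]oxy}-3-oxopentanoic acid (β-keto acid, not isolated) | OC(=O)C(O[C@@H](CCCl)C#C)C(=O)CCCl | intermediate
12 | (5S)-5-(2-chloroethyl)-3-(3-chloropropanoyl)-6-methylidene-1,4-dioxan-2-one (C3 epimers, partly enol) | O=C1OC(=C)[C@H](CCCl)OC1C(=O)CCCl | intermediate
13 | acrolein | C=CC=O | starting material
14 | (3R,5S)-5-(2-chloroethyl)-3-(3-chloropropanoyl)-6-methylidene-3-(3-oxopropyl)-1,4-dioxan-2-one | O=CCC[C@]1(C(=O)CCCl)O[C@@H](CCCl)C(=C)OC1=O | intermediate
15 | (3R,5S)-5-(2-chloroethyl)-3-(3-chloropropanoyl)-3-[2-(1,3-dioxolan-2-yl)ethyl]-6-methylidene-1,4-dioxan-2-one | O1CCOC1CC[C@]2(C(=O)CCCl)O[C@@H](CCCl)C(=C)OC2=O | intermediate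
16 | (3R,5S)-5-(2-chloroethyl)-3-[2-(1,3-dioxolan-2-yl)ethyl]-6-methylidene-3-(prop-2-enoyl)-1,4-dioxan-2-one (key-step precursor) | O1CCOC1CC[C@]2(C(=O)C=C)O[C@@H](CCCl)C(=C)OC2=O | intermediate
17 | (1R,5R,9S)-9-(2-chloroethyl)-1-[2-(1,3-dioxolan-2-yl)ethyl]-5-methyl-6,8-dioxabicyclo[3.2.2]nonane-2,7-dione (key-step product) | O1CCOC1CC[C@@]23O[C@@H](CCCl)[C@@](C)(CCC2=O)OC3=O | intermediate
18 | (1R,5R,9S)-1-[2-(1,3-dioxolan-2-yl)ethyl]-9-(2-iodoethyl)-5-methyl-6,8-dioxabicyclo[3.2.2]nonane-2,7-dione | O1CCOC1CC[C@@]23O[C@@H](CCI)[C@@](C)(CCC2=O)OC3=O | intermediate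
19 | but-2-yn-1-ol | CC#CCO | starting material
20 | sodium 2,2-bis(2-methoxyethoxy)-3-methyl-2,5-dihydro-1,2-oxaaluminol-2-uide (cyclic alkenylaluminate, not isolated) | CC1=CCO[Al-]1(OCCOC)OCCOC.[Na+] | intermediate
21 | (Z)-3-iodobut-2-en-1-ol | C/C(I)=C/CO | intermediate
22 | tert-butyl{[(2Z)-3-iodobut-2-en-1-yl]oxy}diphenylsilane | C/C(I)=C/CO[Si](c1ccccc1)(c1ccccc1)C(C)(C)C | intermediate
23 | alkylzinc iodide of 18 (C4–ZnI, not isolated) | O1CCOC1CC[C@@]23O[C@@H](CC[Zn]I)[C@@](C)(CCC2=O)OC3=O | intermediate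
24 | (1R,5R,9S)-9-[(3Z)-5-{[tert-butyl(diphenyl)silyl]oxy}-3-methylpent-3-en-1-yl]-1-[2-(1,3-dioxolan-2-yl)ethyl]-5-methyl-6,8-dioxabicyclo[3.2.2]nonane-2,7-dione | O1CCOC1CC[C@@]23O[C@@H](CC/C(C)=C\CO[Si](c4ccccc4)(c4ccccc4)C(C)(C)C)[C@@](C)(CCC2=O)OC3=O | intermediate
25 | 3-[(1R,5R,9S)-9-[(3Z)-5-{[tert-butyl(diphenyl)silyl]oxy}-3-methylpent-3-en-1-yl]-5-methyl-2,7-dioxo-6,8-dioxabicyclo[3.2.2]nonan-1-yl]propanal | O=CCC[C@@]12O[C@@H](CC/C(C)=C\CO[Si](c3ccccc3)(c3ccccc3)C(C)(C)C)[C@@](C)(CCC1=O)OC2=O | intermediate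
26 | (1R,5R,9S)-9-[(3Z)-5-{[tert-butyl(diphenyl)silyl]oxy}-3-methylpent-3-en-1-yl]-1-[(3Z)-4-iodopent-3-en-1-yl]-5-methyl-6,8-dioxabicyclo[3.2.2]nonane-2,7-dione | C/C(I)=C/CC[C@@]12O[C@@H](CC/C(C)=C\CO[Si](c3ccccc3)(c3ccccc3)C(C)(C)C)[C@@](C)(CCC1=O)OC2=O | intermediate
27 | (1R,2S,5R,9S)-9-[(3Z)-5-{[tert-butyl(diphenyl)silyl]oxy}-3-methylpent-3-en-1-yl]-2-hydroxy-1-[(3Z)-4-iodopent-3-en-1-yl]-5-methyl-6,8-dioxabicyclo[3.2.2]nonan-7-one | C/C(I)=C/CC[C@@]12O[C@@H](CC/C(C)=C\CO[Si](c3ccccc3)(c3ccccc3)C(C)(C)C)[C@@](C)(CC[C@@H]1O)OC2=O | intermediate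
28 | (1R,2S,5R,9S)-9-[(3Z)-5-{[tert-butyl(diphenyl)silyl]oxy}-3-methylpent-3-en-1-yl]-2-hydroxy-1-[(3Z)-5-hydroxy-4-methylpent-3-en-1-yl]-5-methyl-6,8-dioxabicyclo[3.2.2]nonan-7-one | C/C(=C/CC[C@@]12O[C@@H](CC/C(C)=C\CO[Si](c3ccccc3)(c3ccccc3)C(C)(C)C)[C@@](C)(CC[C@@H]1O)OC2=O)CO | intermediate
29 | (1R,2S,5R,9S)-2-hydroxy-1-[(3Z)-5-hydroxy-4-methylpent-3-en-1-yl]-9-[(3Z)-5-hydroxy-3-methylpent-3-en-1-yl]-5-methyl-6,8-dioxabicyclo[3.2.2]nonan-7-one | C/C(=C/CC[C@@]12O[C@@H](CC/C(C)=C\CO)[C@@](C)(CC[C@@H]1O)OC2=O)CO | target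

**Step count**

Total: 20 steps. Longest linear sequence: 16 steps (steps 1–3, 6–12, 15–20, from 3-chloropropanoyl chloride).

**Steps most likely to fail**

Step 11. The hydride may transfer its hydrogen atom to the vinyl ketone (conjugate reduction), because an acyloxy-substituted alkene is a poorer donor than an enol ether, or the C7 radical may be reduced before the seven-membered closure. The fallback makes the same radical by classical tin hydride chemistry. It sets out from 15: acid-catalysed Markovnikov addition of benzeneselenol (PhSeH, cat. camphorsulfonic acid, CH2Cl2, −40 °C) across the enol lactone should give the tertiary C7 phenyl selenide F1. Et3N then eliminates HCl to the selenide enone F2. Slow addition of Bu3SnH with AIBN in benzene at 80 °C abstracts selenium, and the C7 radical closes the bridge by Giese cyclisation, which returns to the route at 17.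

Step 7. The free β-keto acid may lose CO2 before it cyclises, or the ketone oxygen or the enolisable C11 may attack the gold-bound alkyne in competition with the carboxylate. The fallback builds the lactone first and the ketone second. It sets out from 5: Rh2(OAc)4-catalysed O–H insertion with tert-butyl diazoacetate should give the glycolate ether F3. TFA gives the alkoxyacetic acid F4, which has no second nucleophile and cannot decarboxylate, and AuCl/K2CO3 closes it to the 3-unsubstituted enol lactone F5. Its lithium enolate (LiN(SiMe3)2, 2 equiv, THF, −78 °C) is C-acylated with acid chloride 1 in a crossed Claisen condensation, which returns to the route at 12.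

Step 18. The cage may override the catalyst so that hydride arrives from the lactone-bridge groove and the C10 epimer predominates. The fallback inverts the centre instead of selecting a face. It sets out from 26, whose reduction in that case gives the 2R alcohol F6. A Mitsunobu reaction (4-nitrobenzoic acid, PPh3, DIAD, THF) inverts C10 to the 2S 4-nitrobenzoate F7. The Stille hydroxymethylation of step 19 is run on this ester to give the hydroxymethyl ester F8, and K2CO3 in MeOH at 0 °C removes the activated benzoate, which returns to the route at 28.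

Further compounds
F1 | step 11 | (3R,5S)-5-(2-chloroethyl)-3-(3-chloropropanoyl)-3-[2-(1,3-dioxolan-2-yl)ethyl]-6-methyl-6-(phenylselanyl)-1,4-dioxan-2-one (C6 epimers) | O1CCOC1CC[C@]2(C(=O)CCCl)O[C@@H](CCCl)C(C)([Se]c3ccccc3)OC2=O
F2 | step 11 | (3R,5S)-5-(2-chloroethyl)-3-[2-(1,3-dioxolan-2-yl)ethyl]-6-methyl-6-(phenylselanyl)-3-(prop-2-enoyl)-1,4-dioxan-2-one (C6 epimers) | O1CCOC1CC[C@]2(C(=O)C=C)O[C@@H](CCCl)C(C)([Se]c3ccccc3)OC2=O
F3 | step 7 | tert-butyl 2-{[(3S)-5-chloropent-1-yn-3-yl]oxy}acetate | CC(C)(C)OC(=O)CO[C@@H](CCCl)C#C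
F4 | step 7 | 2-{[(3S)-5-chloropent-1-yn-3-yl]oxy}acetic acid | OC(=O)CO[C@@H](CCCl)C#C
F5 | step 7 | (5S)-5-(2-chloroethyl)-6-methylidene-1,4-dioxan-2-one | O=C1OC(=C)[C@H](CCCl)OC1
F6 | step 18 | (1R,2R,5R,9S)-9-[(3Z)-5-{[tert-butyl(diphenyl)silyl]oxy}-3-methylpent-3-en-1-yl]-2-hydroxy-1-[(3Z)-4-iodopent-3-en-1-yl]-5-methyl-6,8-dioxabicyclo[3.2.2]nonan-7-one | C/C(I)=C/CC[C@@]12O[C@@H](CC/C(C)=C\CO[Si](c3ccccc3)(c3ccccc3)C(C)(C)C)[C@@](C)(CC[C@H]1O)OC2=O
F7 | step 18 | (1R,2S,5R,9S)-9-[(3Z)-5-{[tert-butyl(diphenyl)silyl]oxy}-3-methylpent-3-en-1-yl]-1-[(3Z)-4-iodopent-3-en-1-yl]-5-methyl-7-oxo-6,8-dioxabicyclo[3.2.2]nonan-2-yl 4-nitrobenzoate | C/C(I)=C/CC[C@@]12O[C@@H](CC/C(C)=C\CO[Si](c3ccccc3)(c3ccccc3)C(C)(C)C)[C@@](C)(CC[C@@H]1OC(=O)c3ccc(cc3)[N+](=O)[O-])OC2=O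
F8 | step 18 | (1R,2S,5R,9S)-9-[(3Z)-5-{[tert-butyl(diphenyl)silyl]oxy}-3-methylpent-3-en-1-yl]-1-[(3Z)-5-hydroxy-4-methylpent-3-en-1-yl]-5-methyl-7-oxo-6,8-dioxabicyclo[3.2.2]nonan-2-yl 4-nitrobenzoate | C/C(=C/CC[C@@]12O[C@@H](CC/C(C)=C\CO[Si](c3ccccc3)(c3ccccc3)C(C)(C)C)[C@@](C)(CC[C@@H]1OC(=O)c3ccc(cc3)[N+](=O)[O-])OC2=O)CO
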